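**Retrosynthetic overview**
1. Position labels: C1 = lactone C=O, C2(Me), C3 = ketone, C4 = C(OH)(CH2OH), C5, C6(Me)=C7, C8(Me), C9, C10(=CH2), C11=C12(Me), C13 = CH(Et)–O. Last step: hydrolysis of an acetonide across the C4 hydroxyl and the CH2OH oxygen; C2 settles by enolisation.
2. Key step and only ring closure (the 14-membered lactone, closed last in the skeleton): C2–C3 by nickel-mediated reductive acyl–alkyl coupling. The C2 α-ester radical from a 2-bromopropanoate on O13 is captured by the C3 acyl-nickel.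
3. O13–C1 by acylation; C10–C11 by Zr-catalysed carboalumination of (3R)-pent-1-yn-3-ol and Pd coupling with a C10 vinyl bromide.
4. C4–C5, the C4 stereocentre and the E-C6=C7 alkene by Ireland–Claisen rearrangement of a glycerate-acetonide ester of the C7 allylic alcohol (chirality transfer C7 → C4).
5. C7/C8 alcohol: Evans alkylation with 2,3-dibromopropene (C8), isopropenyl Grignard on the Weinreb amide, CBS reduction (C7).

Assumption: C2 lies between two carbonyls and is configurationally labile, so the (2S) epimer of the target is taken as the thermodynamic one; (3R)-pent-1-yn-3-ol and racemic methyl glycerate are taken as catalogue compounds.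

**Step 1**
Reactants: 1 propanoyl chloride
Product: 2 (4S)-4-benzyl-3-propanoyl-1,3-oxazolidin-2-one
Conditions: (4S)-4-benzyl-1,3-oxazolidin-2-one, n-BuLi, THF, −78 °C; then 1, −78 → 0 °C
Reagents that add atoms: (4S)-4-benzyl-1,3-oxazolidin-2-one (chiral auxiliary, recovered in step 3), O=C1N[C@@H](Cc2ccccc2)CO1
Why: N-acylation of the lithiated Evans auxiliary; no stereocentre is formed.

**Step 2**
Reactants: 2 (4S)-4-benzyl-3-propanoyl-1,3-oxazolidin-2-one; 3 2,3-dibromoprop-1-ene
Product: 4 (4S)-4-benzyl-3-[(2R)-4-bromo-2-methylpent-4-enoyl]-1,3-oxazolidin-2-one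
Conditions: NaN(SiMe3)2, THF, −78 °C; then 3, −78 → −45 °C
Reagents that add atoms: none
Why: Evans asymmetric alkylation; the chelated Z-enolate is alkylated by the allylic bromide on the face opposite the benzyl group, which sets C8 as R.

**Step 3**
Reactants: 4 (4S)-4-benzyl-3-[(2R)-4-bromo-2-methylpent-4-enoyl]-1,3-oxazolidin-2-one
Product: 5 (2R)-4-bromo-N-methoxy-N,2-dimethylpent-4-enamide
Conditions: MeNH(OMe)·HCl, AlMe3, CH2Cl2, −10 → 23 °C; cold 1 M HCl work-up
Reagents that add atoms: N,O-dimethylhydroxylamine hydrochloride, CNOC.Cl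
Why: Weinreb transamidation by the aluminium amide at the exocyclic imide carbonyl; C8 is untouched.

**Step 4**
Reactants: 5 (2R)-4-bromo-N-methoxy-N,2-dimethylpent-4-enamide; 6 prop-1-en-2-ylmagnesium bromide
Product: 7 (4R)-6-bromo-2,4-dimethylhepta-1,6-dien-3-one
Conditions: THF, −78 → 0 °C; poured into cold 1 M HCl
Reagents that add atoms: none
Why: Weinreb ketone synthesis; the magnesium chelate stops after one addition, and a Grignard reagent does not exchange with the vinyl bromide.

**Step 5**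
Reactants: 7 (4R)-6-bromo-2,4-dimethylhepta-1,6-dien-3-one
Product: 8 (3S,4R)-6-bromo-2,4-dimethylhepta-1,6-dien-3-ol
Conditions: 1-methyl-3,3-diphenyltetrahydro-1H,3H-pyrrolo[1,2-c][1,3,2]oxazaborole (0.2 equiv, the enantiomer that furnishes 8), BH3·SMe2, THF, −30 °C; MeOH quench
Reagents that add atoms: none
Why: Corey–Bakshi–Shibata reduction; with the isopropenyl group as the large substituent the chosen catalyst enantiomer gives the (3S) carbinol (C7, syn to the C8 methyl) by reagent control against the weak Felkin bias.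

**Step 6**
Reactants: 9 methyl 2,3-dihydroxypropanoate (racemic methyl glycerate)
Product: 11 2,2-dimethyl-1,3-dioxolane-4-carboxylic acid (racemic), via methyl glycerate acetonide 10 (not isolated)
Conditions: Me2C(OMe)2, TsOH·H2O (cat.), acetone, 23 °C; then LiOH, THF/H2O, 0 °C; cold 1 M HCl to pH 3
Reagents that add atoms: 2,2-dimethoxypropane, COC(C)(C)OC; lithium hydroxide, [Li+].[OH-]
Why: acetonide formation on the 1,2-diol followed by saponification in the same flask; the stereocentre is irrelevant because it is erased in step 8.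

**Step 7**
Reactants: 8 (3S,4R)-6-bromo-2,4-dimethylhepta-1,6-dien-3-ol; 11 2,2-dimethyl-1,3-dioxolane-4-carboxylic acid
Product: 12 (3S,4R)-6-bromo-2,4-dimethylhepta-1,6-dien-3-yl 2,2-dimethyl-1,3-dioxolane-4-carboxylate (both epimers at the dioxolane carbon)
Conditions: N,N′-dicyclohexylcarbodiimide, 4-(dimethylamino)pyridine (cat.), CH2Cl2, 0 → 23 °C
Reagents that add atoms: none
Why: Steglich esterification of the secondary allylic alcohol; no stereocentre of the target is affected.

**Step 8**
Reactants: 12 (3S,4R)-6-bromo-2,4-dimethylhepta-1,6-dien-3-yl 2,2-dimethyl-1,3-dioxolane-4-carboxylate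
Product: 15 (4R)-4-[(2E,4R)-6-bromo-2,4-dimethylhepta-2,6-dien-1-yl]-2,2-dimethyl-1,3-dioxolane-4-carboxylic acid, via silyl ketene acetal 13 (not isolated), via trimethylsilyl ester 14 (not isolated)
Conditions: LiN(SiMe3)2, Me3SiCl/Et3N, THF, −78 → 23 °C, then 50 °C; 1 M NaOH, then citric acid to pH 4
Reagents that add atoms: none
Why: Ireland–Claisen rearrangement; chelation-controlled enolisation places OSiMe3 cis to the ring oxygen, and the chair transition state with the C8 chain equatorial forms C4–C5, gives the E-C6=C7 alkene and transfers C7 (S) to C4 (R), while the ring-held β-oxygen cannot eliminate.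

**Step 9**
Reactants: 15 (4R)-4-[(2E,4R)-6-bromo-2,4-dimethylhepta-2,6-dien-1-yl]-2,2-dimethyl-1,3-dioxolane-4-carboxylic acid; 16 (3R)-pent-1-yn-3-ol
Product: 18 (4R)-4-[(2E,4R,7E,9R)-9-hydroxy-2,4,8-trimethyl-6-methylideneundeca-2,7-dien-1-yl]-2,2-dimethyl-1,3-dioxolane-4-carboxylic acid, via alkenylalane 17 (not isolated)
Conditions: 16, AlMe3 (3.5 equiv), Cp2ZrCl2 (0.25 equiv), CH2Cl2, 0 → 23 °C; then 15, ZnCl2, Pd(PPh3)4 (5 mol%), THF, 23 → 45 °C; cold dilute HCl work-up
Reagents that add atoms: trimethylaluminium, C[Al](C)C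
Why: Negishi Zr-catalysed syn-carboalumination (Me to C12, Al to C11, E) followed by Pd-catalysed, zinc-accelerated alkenyl–alkenyl cross-coupling with retention of geometry forms C10–C11; C13 (R) comes from the chiral alkynol, and the acid is carried as its aluminium carboxylate.

**Step 10**
Reactants: 18 (4R)-4-[(2E,4R,7E,9R)-9-hydroxy-2,4,8-trimethyl-6-methylideneundeca-2,7-dien-1-yl]-2,2-dimethyl-1,3-dioxolane-4-carboxylic acid; 19 2-bromopropanoyl bromide (racemic)
Product: 20 (4R)-4-[(2E,4R,7E,9R)-9-(2-bromopropanoyloxy)-2,4,8-trimethyl-6-methylideneundeca-2,7-dien-1-yl]-2,2-dimethyl-1,3-dioxolane-4-carboxylic acid (both epimers at CHBr)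
Conditions: 19 (2.5 equiv), pyridine, CH2Cl2, −20 → 0 °C; aqueous NaHCO3, then pH 4 buffer
Reagents that add atoms: none
Why: O-acylation of the C13 alcohol by the acyl bromide; the mixed anhydride formed at the hindered acid is hydrolysed in the work-up, and the CHBr configuration is irrelevant.

**Step 11**
Reactants: 20 (4R)-4-[(2E,4R,7E,9R)-9-(2-bromopropanoyloxy)-2,4,8-trimethyl-6-methylideneundeca-2,7-dien-1-yl]-2,2-dimethyl-1,3-dioxolane-4-carboxylic acid
Product: 22 (5R,7RS,10R,11E,15R,16E)-10-ethyl-2,2,7,11,15,17-hexamethyl-13-methylidene-1,3,9-trioxaspiro[4.13]octadeca-11,16-diene-6,8-dione (the acetonide of the target), via acid chloride 21 (not isolated)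
Conditions: 1-chloro-N,N,2-trimethylprop-1-en-1-amine, CH2Cl2, 0 → 23 °C; then syringe-pump addition (12 h) in THF to NiBr2·(MeOCH2CH2OMe) (0.5 equiv), 4,4′-di-tert-butyl-2,2′-bipyridine (0.55 equiv), Mn powder (5 equiv), N,N-dimethylacetamide, 0 → 23 °C, final 2 mM
Reagents that add atoms: none
Why: Proposed new method: the acyl chloride adds oxidatively to zerovalent nickel, monovalent nickel abstracts bromine from the tethered 2-bromopropanoate, and the C2 α-ester radical is captured by the divalent acyl-nickel, so that reductive elimination from trivalent nickel forms the C2–C3 bond and the 14-membered ring directly at the β-keto-lactone oxidation level (no enolate is involved, so there is no Claisen-type self-quench, and slow addition to a large nickel charge keeps each radical near its own acyl-nickel); the closest known chemistry is the nickel-catalysed reductive ketone synthesis from acid chlorides and alkyl halides together with nickel reductive couplings of α-halo esters; C2 forms as an epimer mixture.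

**Step 12**
Reactants: 22 the acetonide of the target (C2 epimer mixture)
Product: 23 (3S,5R,7E,9R,12E,14R)-14-ethyl-5-hydroxy-5-(hydroxymethyl)-3,7,9,13-tetramethyl-11-methylidene-1-oxacyclotetradeca-7,12-diene-2,4-dione (the target)
Conditions: CF3CO2H/H2O (9:1), CH2Cl2, 0 → 23 °C
Reagents that add atoms: none
Why: acid-catalysed acetal hydrolysis frees the C4 hydroxyl and the CH2OH with C4 unchanged, and under the same acid C2 equilibrates through the enol to the (2S) epimer assumed to be thermodynamic.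

**Compound list**
1 | propanoyl chloride | CCC(=O)Cl | starting material
2 | (4S)-4-benzyl-3-propanoyl-1,3-oxazolidin-2-one | CCC(=O)N1[C@@H](Cc2ccccc2)COC1=O | intermediate
3 | 2,3-dibromoprop-1-ene | C=C(Br)CBr | starting material
4 | (4S)-4-benzyl-3-[(2R)-4-bromo-2-methylpent-4-enoyl]-1,3-oxazolidin-2-one | C=C(Br)C[C@@H](C)C(=O)N1[C@@H](Cc2ccccc2)COC1=O | intermediate
5 | (2R)-4-bromo-N-methoxy-N,2-dimethylpent-4-enamide | C=C(Br)C[C@@H](C)C(=O)N(C)OC | intermediate
6 | prop-1-en-2-ylmagnesium bromide | CC(=C)[Mg]Br | starting material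
7 | (4R)-6-bromo-2,4-dimethylhepta-1,6-dien-3-one | C=C(Br)C[C@@H](C)C(=O)C(C)=C | intermediate
8 | (3S,4R)-6-bromo-2,4-dimethylhepta-1,6-dien-3-ol | C=C(Br)C[C@@H](C)[C@H](O)C(C)=C | intermediate
9 | methyl 2,3-dihydroxypropanoate (racemic) | COC(=O)C(O)CO | starting material
10 | methyl 2,2-dimethyl-1,3-dioxolane-4-carboxylate (racemic) | COC(=O)C1COC(C)(C)O1 | intermediate
11 | 2,2-dimethyl-1,3-dioxolane-4-carboxylic acid (racemic) | OC(=O)C1COC(C)(C)O1 | intermediate
12 | (3S,4R)-6-bromo-2,4-dimethylhepta-1,6-dien-3-yl 2,2-dimethyl-1,3-dioxolane-4-carboxylate | C=C(Br)C[C@@H](C)[C@H](OC(=O)C1COC(C)(C)O1)C(C)=C | intermediate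
13 | trimethylsilyl ketene acetal of 12 (OSiMe3 cis to the ring oxygen) | C=C(Br)C[C@@H](C)[C@H](O/C(O[Si](C)(C)C)=C1\COC(C)(C)O1)C(C)=C | intermediate
14 | trimethylsilyl (4R)-4-[(2E,4R)-6-bromo-2,4-dimethylhepta-2,6-dien-1-yl]-2,2-dimethyl-1,3-dioxolane-4-carboxylate | C[Si](C)(C)OC(=O)[C@@]1(C/C(C)=C/[C@H](C)CC(Br)=C)COC(C)(C)O1 | intermediate
15 | (4R)-4-[(2E,4R)-6-bromo-2,4-dimethylhepta-2,6-dien-1-yl]-2,2-dimethyl-1,3-dioxolane-4-carboxylic acid | OC(=O)[C@@]1(C/C(C)=C/[C@H](C)CC(Br)=C)COC(C)(C)O1 | intermediate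
16 | (3R)-pent-1-yn-3-ol | CC[C@@H](O)C#C | starting material
17 | dimethyl[(1E,3R)-3-(dimethylalumanyloxy)-2-methylpent-1-en-1-yl]alumane | CC[C@@H](O[Al](C)C)/C(C)=C/[Al](C)C | intermediate
18 | (4R)-4-[(2E,4R,7E,9R)-9-hydroxy-2,4,8-trimethyl-6-methylideneundeca-2,7-dien-1-yl]-2,2-dimethyl-1,3-dioxolane-4-carboxylic acid | OC(=O)[C@@]1(C/C(C)=C/[C@H](C)CC(=C)/C=C(\C)[C@@H](CC)O)COC(C)(C)O1 | intermediate
19 | 2-bromopropanoyl bromide (racemic) | CC(Br)C(=O)Br | starting material
20 | (4R)-4-[(2E,4R,7E,9R)-9-(2-bromopropanoyloxy)-2,4,8-trimethyl-6-methylideneundeca-2,7-dien-1-yl]-2,2-dimethyl-1,3-dioxolane-4-carboxylic acid | OC(=O)[C@@]1(C/C(C)=C/[C@H](C)CC(=C)/C=C(\C)[C@@H](CC)OC(=O)C(C)Br)COC(C)(C)O1 | intermediate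
21 | (4R)-4-[(2E,4R,7E,9R)-9-(2-bromopropanoyloxy)-2,4,8-trimethyl-6-methylideneundeca-2,7-dien-1-yl]-2,2-dimethyl-1,3-dioxolane-4-carbonyl chloride | ClC(=O)[C@@]1(C/C(C)=C/[C@H](C)CC(=C)/C=C(\C)[C@@H](CC)OC(=O)C(C)Br)COC(C)(C)O1 | intermediate
22 | (5R,7RS,10R,11E,15R,16E)-10-ethyl-2,2,7,11,15,17-hexamethyl-13-methylidene-1,3,9-trioxaspiro[4.13]octadeca-11,16-diene-6,8-dione | C=C1/C=C(\C)[C@@H](CC)OC(=O)C(C)C(=O)[C@]2(COC(C)(C)O2)C/C(C)=C/[C@H](C)C1 | intermediate
23 | (3S,5R,7E,9R,12E,14R)-14-ethyl-5-hydroxy-5-(hydroxymethyl)-3,7,9,13-tetramethyl-11-methylidene-1-oxacyclotetradeca-7,12-diene-2,4-dione | C=C1/C=C(\C)[C@@H](CC)OC(=O)[C@@H](C)C(=O)[C@](O)(CO)C/C(C)=C/[C@H](C)C1 | target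

**Step count**
Total: 12 steps. Longest linear sequence: 11 steps (1 → 23 through steps 1–5 and 7–12; step 6 is a one-step side branch).

**Three steps most likely to fail**

Step 11 (radical macrocyclisation). This is an unprecedented ring closure. The C2 radical may be reduced or captured by another chain before it meets its own acyl-nickel, and the hindered α-alkoxy acyl-nickel may lose CO. The fallback sets out from 18 and comes back at 22. Compound 18 is treated with 2,2′-dipyridyl disulfide and PPh3 to give S-(pyridin-2-yl) (4R)-4-[(2E,4R,7E,9R)-9-hydroxy-2,4,8-trimethyl-6-methylideneundeca-2,7-dien-1-yl]-2,2-dimethyl-1,3-dioxolane-4-carbothioate F1. An intermolecular nickel-catalysed reductive acyl coupling of this thioester with tert-butyl 2-bromopropanoate (NiCl2·(MeOCH2CH2OMe), 4,4′-di-tert-butyl-2,2′-bipyridine, Mn powder, N,N-dimethylacetamide) still forms C2–C3 from the α-ester radical and gives tert-butyl 3-{(4R)-4-[(2E,4R,7E,9R)-9-hydroxy-2,4,8-trimethyl-6-methylideneundeca-2,7-dien-1-yl]-2,2-dimethyl-1,3-dioxolan-4-yl}-2-methyl-3-oxopropanoate F2. Heating this β-keto ester at 1 mM in toluene at 110 °C releases the acylketene, which the C13 hydroxyl traps to give 22.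

Step 9 (carboalumination and coupling in one flask). The free acid and the acetonide must survive excess AlMe3, and the alkenylalane must couple cleanly with a 1,1-disubstituted vinyl bromide. The fallback sets out from 16 (with 15) and comes back at 18. Carboalumination of 16 is quenched with I2 to give (1E,3R)-1-iodo-2-methylpent-1-en-3-ol F3. Miyaura borylation (bis(pinacolato)diboron, PdCl2(PPh3)2, PPh3, KOPh, toluene, 50 °C) gives (1E,3R)-2-methyl-1-(4,4,5,5-tetramethyl-1,3,2-dioxaborolan-2-yl)pent-1-en-3-ol F4. Suzuki–Miyaura coupling of this boronate with 15 (Pd(PPh3)4, aqueous Cs2CO3, THF, 50 °C) gives 18 without any aluminium Lewis acid.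

Step 5 (CBS reduction). The isopropenyl and the branched alkyl group are of similar size, and the reagent must work against the Felkin preference of the ketone, so the C7 ratio may be poor; C7 controls C4 in step 8. The fallback sets out from 5 and comes back at 8. Reduction of 5 with i-Bu2AlH (THF, −78 °C) gives (2R)-4-bromo-2-methylpent-4-enal F5. Addition of 6 to this aldehyde (Et2O, −78 °C) is Felkin–Anh controlled and gives the 3,4-syn alcohol 8 as the major isomer, which is separated from the anti isomer by chromatography.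

**Further compounds**
F1 | step 11 | S-(pyridin-2-yl) (4R)-4-[(2E,4R,7E,9R)-9-hydroxy-2,4,8-trimethyl-6-methylideneundeca-2,7-dien-1-yl]-2,2-dimethyl-1,3-dioxolane-4-carbothioate | O=C(Sc1ccccn1)[C@@]2(C/C(C)=C/[C@H](C)CC(=C)/C=C(\C)[C@@H](CC)O)COC(C)(C)O2
F2 | step 11 | tert-butyl 3-{(4R)-4-[(2E,4R,7E,9R)-9-hydroxy-2,4,8-trimethyl-6-methylideneundeca-2,7-dien-1-yl]-2,2-dimethyl-1,3-dioxolan-4-yl}-2-methyl-3-oxopropanoate | CC(C(=O)OC(C)(C)C)C(=O)[C@@]1(C/C(C)=C/[C@H](C)CC(=C)/C=C(\C)[C@@H](CC)O)COC(C)(C)O1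
F3 | step 9 | (1E,3R)-1-iodo-2-methylpent-1-en-3-ol | CC[C@@H](O)/C(C)=C/I
F4 | step 9 | (1E,3R)-2-methyl-1-(4,4,5,5-tetramethyl-1,3,2-dioxaborolan-2-yl)pent-1-en-3-ol | CC[C@@H](O)/C(C)=C/B1OC(C)(C)C(C)(C)O1
F5 | step 5 | (2R)-4-bromo-2-methylpent-4-enal | C=C(Br)C[C@@H](C)C=O
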